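**Plan**

1. Cuts: first the helpers (two O-benzyl groups on ring B, an O-acetyl on ring A, an oxazolidinone standing in for the ester OMe). Then the bond from C1 of ring A (the 3-bromo-5-hydroxy-4-methoxyphenyl ring) to C2 of the propanoate, which separates the two halves. Then C1–B of ring A back to C1–H, and the C2–C3 chain of the other half back to the aldehyde carbon of a dibromovanillin.
2. Enabling feature: C2 lies alpha to the ester C=O, so it becomes an enol-type donor once the ester is worn as an N-acyl oxazolidinone. Ring-A C1 is para to the C4 methoxy group and is the only ring CH whose two neighbours (C2, C6) carry H. It is therefore the site of sterically controlled C–H borylation and, as an aryl(mesityl)iodonium, leaves iodine in preference to mesityl. Both carbons are donors by nature; the arene is made the acceptor by polarity reversal through iodine(III).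
3. Forward: the ring-B half from 5-bromovanillin (steps 1–6), the ring-A half from 3-bromo-2-methoxyphenol (steps 7–9), union in step 10, then hydrolysis, esterification and debenzylation (steps 11–13). Both benzene rings are bought; no ring is built.
4. Stereochemistry: the single stereocenter (R at C2) is created in step 10 under control of a chiral copper bis(oxazoline) catalyst. Afterwards C2 meets only hydroperoxide at 0 °C, acid, and BCl3 at −78 °C, none of which should enolise it.

Key step: step 10

Assumption: one enantiomer of the phenyl bis(oxazoline) ligand is taken to deliver the (R) product; the sense of induction is to be established on the first run.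

**Route**

Step 1
Reactants: 1 5-bromovanillin (3-bromo-4-hydroxy-5-methoxybenzaldehyde)
Product: 2 2,3-dibromo-4-hydroxy-5-methoxybenzaldehyde
Conditions: Br2 (1.1 equiv), Fe powder (cat.), AcOH, rt → 50 °C
Reagents that add atoms: bromine, BrBr
Why: Electrophilic aromatic bromination should go to the one free ring position para to the methoxy group, the other free carbon lying between CHO and OMe and being more hindered.

Step 2
Reactants: 2 2,3-dibromo-4-hydroxy-5-methoxybenzaldehyde
Product: 3 2,3-dibromo-4,5-dihydroxybenzaldehyde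
Conditions: BBr3 (3 equiv), CH2Cl2, −78 °C → rt; then H2O
Reagents that add atoms: none
Why: Lewis acid O-demethylation of an aryl methyl ether (BBr3 ether cleavage) should free the catechol while the aldehyde and the aryl bromides stay intact, the boron aryloxide being hydrolysed on work-up.

Step 3
Reactants: 3 2,3-dibromo-4,5-dihydroxybenzaldehyde
Product: 4 4,5-bis(benzyloxy)-2,3-dibromobenzaldehyde
Conditions: BnBr (2.5 equiv), K2CO3 (3 equiv), DMF, 60 °C
Reagents that add atoms: benzyl bromide, BrCc1ccccc1
Why: Williamson etherification of both acidic bromophenol oxygens should protect the catechol in a form that withstands formate, amide base, silyl triflate and peroxide in the later steps.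

Step 4
Reactants: 4 4,5-bis(benzyloxy)-2,3-dibromobenzaldehyde
Product: 7 3-[4,5-bis(benzyloxy)-2,3-dibromophenyl]propanoic acid, via arylidene Meldrum's acid 5 (not isolated), via benzyl Meldrum's acid 6 (not isolated)
Conditions: Meldrum's acid (1.1 equiv), HCO2H/Et3N (5:2), 95 °C
Reagents that add atoms: Meldrum's acid, CC1(C)OC(=O)CC(=O)O1
Why: Knoevenagel condensation, conjugate hydride transfer from triethylammonium formate, and hydrolytic ring opening with decarboxylation should run in one pot (reductive Knoevenagel homologation), and because no metal is present the aryl bromides and benzyl ethers are not at risk.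

Step 5
Reactants: 7 3-[4,5-bis(benzyloxy)-2,3-dibromophenyl]propanoic acid; 8 1,3-oxazolidin-2-one
Product: 10 3-{3-[4,5-bis(benzyloxy)-2,3-dibromophenyl]propanoyl}-1,3-oxazolidin-2-one, via mixed pivalic anhydride 9 (not isolated)
Conditions: PivCl, Et3N, THF, −20 → 0 °C; then LiCl, 8, 0 °C → rt
Reagents that add atoms: pivaloyl chloride, CC(C)(C)C(Cl)=O (its acyl group is held only in intermediate 9; nothing of it remains in 10)
Why: N-Acylation through a mixed anhydride should occur at the less hindered, non-pivaloyl carbonyl with the LiCl-activated oxazolidinone, installing the two-point-binding helper needed by the copper catalyst.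

Step 6
Reactants: 10 3-{3-[4,5-bis(benzyloxy)-2,3-dibromophenyl]propanoyl}-1,3-oxazolidin-2-one
Product: 12 3-[(1Z)-3-[4,5-bis(benzyloxy)-2,3-dibromophenyl]-1-(trimethylsilyloxy)prop-1-en-1-yl]-1,3-oxazolidin-2-one, via sodium enolate 11 (not isolated)
Conditions: NaHMDS (1.1 equiv), THF, −78 °C; TMSCl (1.3 equiv), −78 °C → rt; filtered under argon and used crude
Reagents that add atoms: chlorotrimethylsilane, C[Si](C)(C)Cl
Why: Deprotonation of the imide should give the chelated (Z)-enolate, which is O-silylated (silyl ketene N,O-acetal formation) with the geometry retained, and an amide base does not exchange aryl bromides.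

Step 7
Reactants: 13 3-bromo-2-methoxyphenol
Product: 14 3-bromo-2-methoxyphenyl acetate
Conditions: Ac2O, pyridine, DMAP (cat.), CH2Cl2, rt
Reagents that add atoms: acetic anhydride, CC(=O)OC(C)=O
Why: DMAP-catalysed O-acetylation should mask the phenol with a group that has no aryl C–H to compete in the borylation, tolerates BF3 and silyl triflate, and later falls off under the peroxide hydrolysis.

Step 8
Reactants: 14 3-bromo-2-methoxyphenyl acetate
Product: 16 [3-(acetyloxy)-5-bromo-4-methoxyphenyl]boronic acid, via aryl pinacol boronate 15 (not isolated)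
Conditions: [Ir(OMe)(cod)]2 (1.5 mol %), dtbpy (3 mol %), B2pin2 (0.6 equiv), THF, 70 °C; then NaIO4, 1 M aq HCl, THF/H2O, rt
Reagents that add atoms: bis(pinacolato)diboron, CC1(C)OB(OC1(C)C)B1OC(C)(C)C(C)(C)O1; water, O
Why: Iridium-catalysed aromatic C–H borylation is sterically controlled and should take the only ring CH without an ortho substituent (para to OMe, meta to Br and OAc), leaving the C–Br bond alone, after which periodate cleaves the pinacol to free the boronic acid.

Step 9
Reactants: 16 [3-(acetyloxy)-5-bromo-4-methoxyphenyl]boronic acid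
Product: 17 [3-(acetyloxy)-5-bromo-4-methoxyphenyl](2,4,6-trimethylphenyl)iodonium trifluoromethanesulfonate
Conditions: MesI(OAc)2 (1.1 equiv), BF3·OEt2 (1.1 equiv), CH2Cl2, 0 °C → rt; then sat. aq NaOTf
Reagents that add atoms: 2-(diacetoxyiodo)-1,3,5-trimethylbenzene, CC(=O)OI(OC(C)=O)c1c(C)cc(C)cc1C; sodium trifluoromethanesulfonate, [Na+].[O-]S(=O)(=O)C(F)(F)F
Why: Boron-to-iodine(III) aryl exchange (ipso substitution of the boronic acid by the BF3-activated iodane) should give the unsymmetrical diaryliodonium salt regiospecifically, and anion metathesis supplies the triflate.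

Step 10
Reactants: 12 3-[(1Z)-3-[4,5-bis(benzyloxy)-2,3-dibromophenyl]-1-(trimethylsilyloxy)prop-1-en-1-yl]-1,3-oxazolidin-2-one; 17 [3-(acetyloxy)-5-bromo-4-methoxyphenyl](2,4,6-trimethylphenyl)iodonium trifluoromethanesulfonate
Product: 18 3-[(2R)-2-[3-(acetyloxy)-5-bromo-4-methoxyphenyl]-3-[4,5-bis(benzyloxy)-2,3-dibromophenyl]propanoyl]-1,3-oxazolidin-2-one
Conditions: Cu(OTf)2 (10 mol %), Ph-BOX [2,2'-(propane-2,2-diyl)bis(4-phenyl-4,5-dihydro-1,3-oxazole)] (12 mol %, the enantiomer that gives (R)-18), 17 (1.3 equiv), CH2Cl2, rt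
Reagents that add atoms: none
Why: Cu(II) is reduced in situ to a Cu(I) bis(oxazoline) complex, which the iodonium salt 17 oxidises to an electrophilic aryl–Cu(III) species with loss of iodomesitylene; the (Z)-ketene aminal 12 binds this centre through its oxazolidinone carbonyl and enol unit, C2 bonds to the aryl group, and loss of TMSOTf with reductive elimination returns Cu(I). The closest known reaction type is the copper bis(oxazoline)-catalysed enantioselective α-arylation of silyl ketene aminals of N-acyl oxazolidinones with diaryliodonium triflates, here a union of two natural donor carbons made possible by umpolung of the arene as a λ3-iodane. No ring is closed. The new stereocenter C2 is set under catalyst control: the C2-symmetric phenyl-substituted ligand on the two-point-bound Cu(III) complex leaves one enantiotopic face of the ketene aminal open to the aryl group, and the defined Z geometry from step 6 lets that facial choice give a single configuration. The step needs transfer of the functionalised aryl and not of mesityl (secured by the two ortho methyl groups of mesityl against the ortho hydrogens at C2 and C6 of ring A), C- and not O-arylation (soft enol carbon, strong Si–O bond), and no reaction at the three C–Br bonds (Cu(I) at room temperature does not insert into aryl bromides). The tertiary α-aryl imide is not enolised under these base-free conditions, so it should neither racemise nor be arylated twice.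

Step 11
Reactants: 18 3-[(2R)-2-[3-(acetyloxy)-5-bromo-4-methoxyphenyl]-3-[4,5-bis(benzyloxy)-2,3-dibromophenyl]propanoyl]-1,3-oxazolidin-2-one
Product: 20 (2R)-3-[4,5-bis(benzyloxy)-2,3-dibromophenyl]-2-(3-bromo-5-hydroxy-4-methoxyphenyl)propanoic acid, via peroxy acid 19 (not isolated)
Conditions: LiOH·H2O (3 equiv), 30% H2O2 (8 equiv), THF/H2O 3:1, 0 °C; aq Na2SO3; 1 M HCl
Reagents that add atoms: hydrogen peroxide, OO
Why: Hydroperoxide-mediated imide hydrolysis should attack the exocyclic carbonyl selectively and, being weakly basic, spare the α-aryl stereocenter, while the aryl acetate is perhydrolysed in the same pot and sulfite reduces the peroxy acid to the acid.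

Step 12
Reactants: 20 (2R)-3-[4,5-bis(benzyloxy)-2,3-dibromophenyl]-2-(3-bromo-5-hydroxy-4-methoxyphenyl)propanoic acid
Product: 21 methyl (2R)-3-[4,5-bis(benzyloxy)-2,3-dibromophenyl]-2-(3-bromo-5-hydroxy-4-methoxyphenyl)propanoate
Conditions: MeOH, H2SO4 (cat.), 45 °C
Reagents that add atoms: methanol, CO
Why: Fischer esterification should convert the acid without touching the phenol or benzyl ethers, and acid catalysis does not enolise the α-aryl centre to a meaningful extent, so a diazoalkane that could O-methylate the phenol is avoided.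

Step 13
Reactants: 21 methyl (2R)-3-[4,5-bis(benzyloxy)-2,3-dibromophenyl]-2-(3-bromo-5-hydroxy-4-methoxyphenyl)propanoate
Product: 22 methyl (2R)-2-(3-bromo-5-hydroxy-4-methoxyphenyl)-3-(2,3-dibromo-4,5-dihydroxyphenyl)propanoate
Conditions: BCl3 (1 M in CH2Cl2, 6 equiv), pentamethylbenzene (8 equiv), CH2Cl2, −78 °C; then MeOH quench
Reagents that add atoms: none
Why: Lewis acid debenzylation with a non-coordinating cation scavenger should cleave both aryl benzyl ethers at −78 °C, where the aryl methyl ether, methyl ester and C–Br bonds are inert and hydrogenolysis (which would remove bromine) is avoided.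

**Compound list**

1 | 5-bromovanillin (3-bromo-4-hydroxy-5-methoxybenzaldehyde) | O=Cc1cc(Br)c(O)c(OC)c1 | starting material
2 | 2,3-dibromo-4-hydroxy-5-methoxybenzaldehyde | O=Cc1cc(OC)c(O)c(Br)c1Br | intermediate
3 | 2,3-dibromo-4,5-dihydroxybenzaldehyde | O=Cc1cc(O)c(O)c(Br)c1Br | intermediate
4 | 4,5-bis(benzyloxy)-2,3-dibromobenzaldehyde | O=Cc1cc(OCc2ccccc2)c(OCc2ccccc2)c(Br)c1Br | intermediate
5 | 5-{[4,5-bis(benzyloxy)-2,3-dibromophenyl]methylidene}-2,2-dimethyl-1,3-dioxane-4,6-dione (arylidene Meldrum's acid, not isolated) | CC1(C)OC(=O)C(=Cc2cc(OCc3ccccc3)c(OCc3ccccc3)c(Br)c2Br)C(=O)O1 | intermediate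
6 | 5-{[4,5-bis(benzyloxy)-2,3-dibromophenyl]methyl}-2,2-dimethyl-1,3-dioxane-4,6-dione (benzyl Meldrum's acid, not isolated) | CC1(C)OC(=O)C(Cc2cc(OCc3ccccc3)c(OCc3ccccc3)c(Br)c2Br)C(=O)O1 | intermediate
7 | 3-[4,5-bis(benzyloxy)-2,3-dibromophenyl]propanoic acid | OC(=O)CCc1cc(OCc2ccccc2)c(OCc2ccccc2)c(Br)c1Br | intermediate
8 | 1,3-oxazolidin-2-one | O=C1NCCO1 | starting material
9 | 3-[4,5-bis(benzyloxy)-2,3-dibromophenyl]propanoic 2,2-dimethylpropanoic anhydride (mixed pivalic anhydride, not isolated) | CC(C)(C)C(=O)OC(=O)CCc1cc(OCc2ccccc2)c(OCc2ccccc2)c(Br)c1Br | intermediate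
10 | 3-{3-[4,5-bis(benzyloxy)-2,3-dibromophenyl]propanoyl}-1,3-oxazolidin-2-one | O=C1OCCN1C(=O)CCc1cc(OCc2ccccc2)c(OCc2ccccc2)c(Br)c1Br | intermediate
11 | sodium (1Z)-3-[4,5-bis(benzyloxy)-2,3-dibromophenyl]-1-(2-oxo-1,3-oxazolidin-3-yl)prop-1-en-1-olate (sodium enolate, not isolated) | [Na+].[O-]/C(N1CCOC1=O)=C\Cc1cc(OCc2ccccc2)c(OCc2ccccc2)c(Br)c1Br | intermediate
12 | 3-[(1Z)-3-[4,5-bis(benzyloxy)-2,3-dibromophenyl]-1-(trimethylsilyloxy)prop-1-en-1-yl]-1,3-oxazolidin-2-one | C[Si](C)(C)O/C(N1CCOC1=O)=C\Cc1cc(OCc2ccccc2)c(OCc2ccccc2)c(Br)c1Br | intermediate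
13 | 3-bromo-2-methoxyphenol | COc1c(O)cccc1Br | starting material
14 | 3-bromo-2-methoxyphenyl acetate | COc1c(OC(C)=O)cccc1Br | intermediate
15 | 3-bromo-2-methoxy-5-(4,4,5,5-tetramethyl-1,3,2-dioxaborolan-2-yl)phenyl acetate (aryl pinacol boronate, not isolated) | COc1c(OC(C)=O)cc(B2OC(C)(C)C(C)(C)O2)cc1Br | intermediate
16 | [3-(acetyloxy)-5-bromo-4-methoxyphenyl]boronic acid | COc1c(OC(C)=O)cc(B(O)O)cc1Br | intermediate
17 | [3-(acetyloxy)-5-bromo-4-methoxyphenyl](2,4,6-trimethylphenyl)iodonium trifluoromethanesulfonate | COc1c(OC(C)=O)cc([I+]c2c(C)cc(C)cc2C)cc1Br.[O-]S(=O)(=O)C(F)(F)F | intermediate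
18 | 3-[(2R)-2-[3-(acetyloxy)-5-bromo-4-methoxyphenyl]-3-[4,5-bis(benzyloxy)-2,3-dibromophenyl]propanoyl]-1,3-oxazolidin-2-one | O=C1OCCN1C(=O)[C@H](Cc1cc(OCc2ccccc2)c(OCc2ccccc2)c(Br)c1Br)c1cc(OC(C)=O)c(OC)c(Br)c1 | intermediate
19 | (2R)-3-[4,5-bis(benzyloxy)-2,3-dibromophenyl]-2-(3-bromo-5-hydroxy-4-methoxyphenyl)propaneperoxoic acid (peroxy acid, not isolated) | OOC(=O)[C@H](Cc1cc(OCc2ccccc2)c(OCc2ccccc2)c(Br)c1Br)c1cc(O)c(OC)c(Br)c1 | intermediate
20 | (2R)-3-[4,5-bis(benzyloxy)-2,3-dibromophenyl]-2-(3-bromo-5-hydroxy-4-methoxyphenyl)propanoic acid | OC(=O)[C@H](Cc1cc(OCc2ccccc2)c(OCc2ccccc2)c(Br)c1Br)c1cc(O)c(OC)c(Br)c1 | intermediate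
21 | methyl (2R)-3-[4,5-bis(benzyloxy)-2,3-dibromophenyl]-2-(3-bromo-5-hydroxy-4-methoxyphenyl)propanoate | COC(=O)[C@H](Cc1cc(OCc2ccccc2)c(OCc2ccccc2)c(Br)c1Br)c1cc(O)c(OC)c(Br)c1 | intermediate
22 | methyl (2R)-2-(3-bromo-5-hydroxy-4-methoxyphenyl)-3-(2,3-dibromo-4,5-dihydroxyphenyl)propanoate | COC(=O)[C@H](Cc1cc(O)c(O)c(Br)c1Br)c1cc(O)c(OC)c(Br)c1 | target

**Step count and risks**

Total steps: 13. Longest linear sequence: 10 steps (1 → 2 → 3 → 4 → 7 → 10 → 12 → 18 → 20 → 21 → 22). The ring-A branch (steps 7–9) joins at step 10.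

Steps most likely to fail:

Step 10. What may go wrong: poor enantiofacial discrimination in the aryl transfer (the bulky 2,3-dibromobenzyl arm may disturb the two-point binding at copper), or protodesilylation of the ketene aminal outrunning arylation. Fallback: control by a covalently bound auxiliary with separation of diastereomers instead of catalyst control. It sets out from acid 7. Acylation of 4-benzyl-1,3-oxazolidin-2-one (as the single enantiomer that leads to R at C2) through the same mixed anhydride 9 (PivCl, Et3N, LiCl, THF) should give the imide 4-benzyl-3-{3-[4,5-bis(benzyloxy)-2,3-dibromophenyl]propanoyl}-1,3-oxazolidin-2-one F1. NaHMDS/TMSCl at −78 °C should give its (Z)-silyl ketene aminal 4-benzyl-3-[(1Z)-3-[4,5-bis(benzyloxy)-2,3-dibromophenyl]-1-(trimethylsilyloxy)prop-1-en-1-yl]-1,3-oxazolidin-2-one F2. Arylation of F2 with 17 under Cu(OTf)2 and an achiral bis(oxazoline) ligand in CH2Cl2 should give two diastereomeric imides; the benzyl group is expected to shield one face and favour the (2R) isomer. That isomer, 3-[(2R)-2-[3-(acetyloxy)-5-bromo-4-methoxyphenyl]-3-[4,5-bis(benzyloxy)-2,3-dibromophenyl]propanoyl]-4-benzyl-1,3-oxazolidin-2-one F3, is separated by chromatography or crystallisation, and the (2S) isomer is recycled by epimerisation with DBU. LiOH/H2O2 then removes auxiliary and acetate (through the same peroxy acid 19), and the route is rejoined at acid 20.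

Step 13. What may go wrong: boron bound to the free ring-A phenol oxygen delivers chloride to the neighbouring methyl ether (chelation-assisted demethylation), or benzyl cations alkylate the electron-rich rings. Fallback: a protecting-group relay that takes the free phenol out of the Lewis acid step. It sets out from 21. Ac2O/pyridine should give methyl (2R)-2-[3-(acetyloxy)-5-bromo-4-methoxyphenyl]-3-[4,5-bis(benzyloxy)-2,3-dibromophenyl]propanoate F4. BCl3/pentamethylbenzene at −78 °C should then give methyl (2R)-2-[3-(acetyloxy)-5-bromo-4-methoxyphenyl]-3-(2,3-dibromo-4,5-dihydroxyphenyl)propanoate F5, in which the methoxy group has no neighbouring boron-bound oxygen. Acid-catalysed methanolysis of the aryl acetate (HCl in MeOH, rt) then gives the target 22.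

Step 11. What may go wrong: attack at the ring carbamate carbonyl of the unsubstituted oxazolidinone, oxidative damage to the freed phenol by peroxide, or partial enolisation of the α-aryl imide before cleavage. Fallback: non-oxidative direct transesterification that bypasses acid 20. It sets out from 18. MeOMgBr (from MeMgBr in MeOH/CH2Cl2, 0 °C) should deliver the methyl ester by chelation-directed exocyclic methanolysis and methanolyse the aryl acetate in the same pot. The route is rejoined at ester 21, step 12 is no longer needed, and no new compound is made.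

**Further compounds**

F1 | step 10 | 4-benzyl-3-{3-[4,5-bis(benzyloxy)-2,3-dibromophenyl]propanoyl}-1,3-oxazolidin-2-one (hand of the auxiliary not drawn in F1–F3) | O=C1OCC(Cc2ccccc2)N1C(=O)CCc1cc(OCc2ccccc2)c(OCc2ccccc2)c(Br)c1Br
F2 | step 10 | 4-benzyl-3-[(1Z)-3-[4,5-bis(benzyloxy)-2,3-dibromophenyl]-1-(trimethylsilyloxy)prop-1-en-1-yl]-1,3-oxazolidin-2-one | C[Si](C)(C)O/C(N1C(Cc2ccccc2)COC1=O)=C\Cc1cc(OCc2ccccc2)c(OCc2ccccc2)c(Br)c1Br
F3 | step 10 | 3-[(2R)-2-[3-(acetyloxy)-5-bromo-4-methoxyphenyl]-3-[4,5-bis(benzyloxy)-2,3-dibromophenyl]propanoyl]-4-benzyl-1,3-oxazolidin-2-one | O=C1OCC(Cc2ccccc2)N1C(=O)[C@H](Cc1cc(OCc2ccccc2)c(OCc2ccccc2)c(Br)c1Br)c1cc(OC(C)=O)c(OC)c(Br)c1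
F4 | step 13 | methyl (2R)-2-[3-(acetyloxy)-5-bromo-4-methoxyphenyl]-3-[4,5-bis(benzyloxy)-2,3-dibromophenyl]propanoate | COC(=O)[C@H](Cc1cc(OCc2ccccc2)c(OCc2ccccc2)c(Br)c1Br)c1cc(OC(C)=O)c(OC)c(Br)c1
F5 | step 13 | methyl (2R)-2-[3-(acetyloxy)-5-bromo-4-methoxyphenyl]-3-(2,3-dibromo-4,5-dihydroxyphenyl)propanoate | COC(=O)[C@H](Cc1cc(O)c(O)c(Br)c1Br)c1cc(OC(C)=O)c(OC)c(Br)c1
F0 | step 11 | none | none
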